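## Retrosynthetic overview

1. The target acid comes from its 2-(trimethylsilyl)ethyl ester by fluoride cleavage, with the isobutyrate already in place.
2. Key C13–C16 disconnection: a (Z)-β-triflyloxy enoate plus (isobutyryloxy)methylzinc iodide, an oxymethyl carbanion equivalent that joins two acceptor carbons. Palladium coupling with retention delivers the whole side arm and the 13Z geometry together.
3. The enol triflate comes from a β-keto ester, made from the N-methoxy-N-methyl amide of the ent-trinorlabd-8(17)-en-13-oic acid and an ester enolate. The exocyclic alkene comes from anti elimination of an equatorial C8–O group.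
4. The amide comes from ent-ambreinolide, made by enantioselective proton-initiated polyene cyclisation of farnesylacetic acid. Ring A closes first, then ring B, then the temporary δ-lactone ring; C5, C9 and C10 are set here.
5. Farnesylacetic acid comes from (2E,6E)-farnesol (via the bromide) and the dianion of acetic acid.

The target is in the ent-labdane series, (5R,9R,10R), with CH2O cis to CO2H (13Z).

Assumption: the binaphthol–SnCl4 acid induces the same sense as with its known homologous substrates (otherwise its mirror-image ligand is used), and 2-(trimethylsilyl)ethyl acetate and chloromethyl 2-methylpropanoate are bought.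

## Route

Step 1
Reactants: 1 (2E,6E)-farnesol
Product: 2 (2E,6E)-farnesyl bromide
Conditions: PBr3 (0.4 equiv), Et2O, −10 → 0 °C, 30 min; used crude
Reagents that add atoms: phosphorus tribromide, BrP(Br)Br
Why: PBr3 converts the primary allylic alcohol into the bromide by SN2 substitution at low temperature, without allylic transposition and with both E alkenes untouched.

Step 2
Reactants: 2 (2E,6E)-farnesyl bromide; 3 acetic acid
Product: 5 (4E,8E)-5,9,13-trimethyltetradeca-4,8,12-trienoic acid (farnesylacetic acid), via lithium 2-lithioacetate 4 (not isolated)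
Conditions: 3 (1.5 equiv), LiN(iPr)2 (3.1 equiv), THF/DMPU, 0 → 40 °C; then 2, 0 °C → rt; dil. HCl work-up
Reagents that add atoms: none
Why: Alkylation of a carboxylic acid dianion (SN2 at the primary allylic bromide) adds the two-carbon acid unit directly as the free acid; no stereocenter is formed and the alkene geometry is not touched.

Step 3
Reactants: 5 (4E,8E)-5,9,13-trimethyltetradeca-4,8,12-trienoic acid
Product: 6 ent-ambreinolide, (5R,8S,9S,10R)-14,15,16-trinorlabdan-13,8-olide
Conditions: (S)-2-(2-fluorobenzyloxy)-2'-hydroxy-1,1'-binaphthyl·SnCl4 (2 equiv), toluene, −78 °C, 72 h; then CF3CO2H, SnCl4, −78 °C; recrystallise (hexane) to >98% ee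
Reagents that add atoms: none
Why: Proposed new method: the Lewis acid-assisted chiral Brønsted acid protonates the terminal isopropylidene group on one enantioface and the (E,E)-triene then closes ring A, ring B and the lactone ring by anti additions through chair–chair folding (Stork–Eschenmoser), which sets C5, C9 and C10 (and C8) in the all-trans ent-labdane arrangement with the acid's chirality fixing the absolute sense; the closest known reaction is the same binaphthol–SnCl4-promoted enantioselective polyene cyclisation of homofarnesoic acid to sclareolide, the substrate here being its one-carbon homologue that closes a six- instead of a five-membered lactone.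

Step 4
Reactants: 6 ent-ambreinolide
Product: 7 (5R,8S,9S,10R)-8-hydroxy-N-methoxy-N-methyl-14,15,16-trinorlabdan-13-amide
Conditions: MeNH(OMe)·HCl (3 equiv), AlMe3 (3 equiv), CH2Cl2, 0 °C → rt; cold dil. HCl work-up
Reagents that add atoms: N,O-dimethylhydroxylamine hydrochloride, CNOC.Cl
Why: Aluminium amide aminolysis of the lactone (Weinreb amide formation) attacks only the acyl carbon, so the C8–O bond and all stereocenters are untouched and the tertiary alcohol is set free.

Step 5
Reactants: 7 (5R,8S,9S,10R)-8-hydroxy-N-methoxy-N-methyl-14,15,16-trinorlabdan-13-amide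
Product: 9 (5R,9R,10R)-N-methoxy-N-methyl-14,15,16-trinorlabd-8(17)-en-13-amide, via tertiary chlorosulfite 8 (not isolated)
Conditions: SOCl2 (1.5 equiv), pyridine (5 equiv), CH2Cl2, −78 °C, 30 min; AgNO3–SiO2 chromatography
Reagents that add atoms: none
Why: The equatorial C8 chlorosulfite has no antiperiplanar ring hydrogen, so the pyridine-mediated E2 elimination takes a hydrogen from the C17 methyl group and gives mainly the exocyclic 8(17)-alkene (about 6:1 over endocyclic isomers expected); C8 ceases to be a stereocenter and C9 is not touched.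

Step 6
Reactants: 9 (5R,9R,10R)-N-methoxy-N-methyl-14,15,16-trinorlabd-8(17)-en-13-amide; 10 2-(trimethylsilyl)ethyl acetate
Product: 12 2-(trimethylsilyl)ethyl (5R,9R,10R)-13-oxo-16-norlabd-8(17)-en-15-oate, via lithium ester enolate 11 (not isolated)
Conditions: 10 (2.5 equiv), LiN(iPr)2 (2.5 equiv), THF, −78 °C, 30 min; then 9, −78 → −20 °C; aq. NH4Cl
Reagents that add atoms: none
Why: Claisen-type acylation of the ester enolate by the N-methoxy-N-methyl amide stops at the β-keto ester without over-addition and brings in C14 and C15 with the fluoride-labile ester already in place.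

Step 7
Reactants: 12 2-(trimethylsilyl)ethyl (5R,9R,10R)-13-oxo-16-norlabd-8(17)-en-15-oate
Product: 13 2-(trimethylsilyl)ethyl (5R,9R,10R,13Z)-13-(trifluoromethylsulfonyloxy)-16-norlabda-8(17),13-dien-15-oate
Conditions: Tf2O (2 equiv), sat. aq. LiOH, toluene, 5 °C, 20 min
Reagents that add atoms: trifluoromethanesulfonic anhydride, O=S(=O)(OS(=O)(=O)C(F)(F)F)C(F)(F)F
Why: O-Triflation of the lithium-chelated β-keto ester enolate under biphasic aqueous LiOH conditions gives the (Z)-enol triflate (triflate cis to the ester) with high selectivity, which fixes the C13=C14 geometry needed in the target.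

Step 8
Reactants: 13 2-(trimethylsilyl)ethyl (5R,9R,10R,13Z)-13-(trifluoromethylsulfonyloxy)-16-norlabda-8(17),13-dien-15-oate; 14 chloromethyl 2-methylpropanoate
Product: 17 2-(trimethylsilyl)ethyl (5R,9R,10R,13Z)-16-(2-methylpropanoyloxy)labda-8(17),13-dien-15-oate, via iodomethyl 2-methylpropanoate 15 (not isolated), via (2-methylpropanoyloxy)methylzinc iodide 16 (not isolated)
Conditions: 14 (3 equiv), NaI (3 equiv), Zn dust (5 equiv; activated with BrCH2CH2Br and Me3SiCl), THF/DMA, 20 °C, 3 h; then 13, Pd(OAc)2 (5 mol %), SPhos (10 mol %), 25 °C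
Reagents that add atoms: none
Why: Proposed new method: zinc inserts into the iodomethyl ester to give a carbonyl-chelated (acyloxy)methylzinc, an oxymethyl carbanion equivalent with reversed polarity at C16, which palladium transfers (oxidative addition of the enol triflate, transmetalation, reductive elimination, all with retention) onto the electrophilic β-carbon C13, so that the C13–C16 bond, the complete isobutyrate arm and the 13Z geometry arrive in one operation; the closest known reactions are those of (pivaloyloxy)methylzinc iodide and its copper derivative with carbon electrophiles and the stereoretentive Negishi coupling of alkylzinc halides with (Z)-β-triflyloxy enoates.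

Step 9
Reactants: 17 2-(trimethylsilyl)ethyl (5R,9R,10R,13Z)-16-(2-methylpropanoyloxy)labda-8(17),13-dien-15-oate
Product: 18 (5R,9R,10R,13Z)-16-(2-methylpropanoyloxy)labda-8(17),13-dien-15-oic acid (16-isobutyryloxy-ent-labda-8(17),13Z-dien-15-oic acid)
Conditions: Bu4NF (2 equiv), THF, 0 °C, 1 h; then cold 0.1 M HCl to pH 4
Reagents that add atoms: none
Why: Fluoride-induced β-elimination of the 2-(trimethylsilyl)ethyl ester frees the acid under non-hydrolytic conditions at 0 °C, which the isobutyrate, the exocyclic alkene and the 13Z double bond tolerate.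

## Compound list

1 | (2E,6E)-farnesol, (2E,6E)-3,7,11-trimethyldodeca-2,6,10-trien-1-ol | CC(C)=CCC/C(C)=C/CC/C(C)=C/CO | starting material
2 | (2E,6E)-farnesyl bromide | CC(C)=CCC/C(C)=C/CC/C(C)=C/CBr | intermediate
3 | acetic acid | CC(=O)O | starting material
4 | lithium 2-lithioacetate (dianion of acetic acid) | [Li]CC(=O)O[Li] | intermediate
5 | (4E,8E)-5,9,13-trimethyltetradeca-4,8,12-trienoic acid (farnesylacetic acid) | CC(C)=CCC/C(C)=C/CC/C(C)=C/CCC(=O)O | intermediate
6 | ent-ambreinolide, (5R,8S,9S,10R)-14,15,16-trinorlabdan-13,8-olide; trans-decalin with trans-fused δ-lactone, O on C8 equatorial and cis to H-5 and H-9, C17 and C20 methyls cis | C[C@]12CC[C@@H]3C(C)(C)CCC[C@@]3(C)[C@@H]1CCC(=O)O2 | intermediate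
7 | (5R,8S,9S,10R)-8-hydroxy-N-methoxy-N-methyl-14,15,16-trinorlabdan-13-amide | C[C@]1(O)CC[C@@H]2C(C)(C)CCC[C@@]2(C)[C@@H]1CCC(=O)N(C)OC | intermediate
8 | tertiary chlorosulfite of 7 (8-O-S(O)Cl) | C[C@]1(OS(=O)Cl)CC[C@@H]2C(C)(C)CCC[C@@]2(C)[C@@H]1CCC(=O)N(C)OC | intermediate
9 | (5R,9R,10R)-N-methoxy-N-methyl-14,15,16-trinorlabd-8(17)-en-13-amide | C=C1CC[C@@H]2C(C)(C)CCC[C@@]2(C)[C@@H]1CCC(=O)N(C)OC | intermediate
10 | 2-(trimethylsilyl)ethyl acetate | CC(=O)OCC[Si](C)(C)C | starting material
11 | lithium ester enolate of 10 | C=C(O[Li])OCC[Si](C)(C)C | intermediate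
12 | 2-(trimethylsilyl)ethyl (5R,9R,10R)-13-oxo-16-norlabd-8(17)-en-15-oate | C=C1CC[C@@H]2C(C)(C)CCC[C@@]2(C)[C@@H]1CCC(=O)CC(=O)OCC[Si](C)(C)C | intermediate
13 | 2-(trimethylsilyl)ethyl (5R,9R,10R,13Z)-13-(trifluoromethylsulfonyloxy)-16-norlabda-8(17),13-dien-15-oate | C=C1CC[C@@H]2C(C)(C)CCC[C@@]2(C)[C@@H]1CC/C(OS(=O)(=O)C(F)(F)F)=C/C(=O)OCC[Si](C)(C)C | intermediate
14 | chloromethyl 2-methylpropanoate (chloromethyl isobutyrate) | CC(C)C(=O)OCCl | starting material
15 | iodomethyl 2-methylpropanoate | CC(C)C(=O)OCI | intermediate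
16 | (2-methylpropanoyloxy)methylzinc iodide | CC(C)C(=O)OC[Zn]I | intermediate
17 | 2-(trimethylsilyl)ethyl (5R,9R,10R,13Z)-16-(2-methylpropanoyloxy)labda-8(17),13-dien-15-oate | C=C1CC[C@@H]2C(C)(C)CCC[C@@]2(C)[C@@H]1CC/C(=C/C(=O)OCC[Si](C)(C)C)COC(=O)C(C)C | intermediate
18 | (5R,9R,10R,13Z)-16-(2-methylpropanoyloxy)labda-8(17),13-dien-15-oic acid | C=C1CC[C@@H]2C(C)(C)CCC[C@@]2(C)[C@@H]1CC/C(=C/C(=O)O)COC(=O)C(C)C | target

## Step count and risks

Total step count: 9. Longest linear sequence: 9 (1 → 18); 3, 10 and 14 enter as bought reagents.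

**Step 8 (key coupling).** The chelated zinc reagent may transmetalate slowly. That would let the alkenylpalladium close onto C8=C17 (5-exo Heck), or let palladium ionise the allylic isobutyrate of the product. The fallback sets out from 9 and comes back at 17, making the same C13–C16 bond from the other side with an acyl anion equivalent. Reduction of 9 with iBu2AlH (THF, −78 °C) gives (5R,9R,10R)-14,15,16-trinorlabd-8(17)-en-13-al F1. A thiazolium-carbene cross-acyloin reaction with paraformaldehyde (3-benzyl-5-(2-hydroxyethyl)-4-methylthiazolium chloride, Et3N, 60 °C) turns it into (5R,9R,10R)-16-hydroxy-14,15-dinorlabd-8(17)-en-13-one F2. Isobutyryl chloride and pyridine give (5R,9R,10R)-13-oxo-14,15-dinorlabd-8(17)-en-16-yl 2-methylpropanoate F3. Wittig olefination with Ph3P=CHCO2CH2CH2SiMe3 in MeOH follows; α-oxygenated carbonyl compounds there lean towards the isomer with the ester cis to the oxygenated carbon. It gives 17 after chromatographic removal of 2-(trimethylsilyl)ethyl (5R,9R,10R,13E)-16-(2-methylpropanoyloxy)labda-8(17),13-dien-15-oate F4. The geometry is less well controlled here than in the main route.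

**Step 3 (enantioselective cyclisation of a new substrate).** The ee may be low, or the reaction may stop short of the lactone. The fallback sets out from 5 and comes back at 6 by resolution. ClSO3H in 2-nitropropane at −78 °C cyclises 5 to rac-ambreinolide F5. AlMe3 and (S)-1-phenylethylamine open it to two diastereomeric hydroxy amides. (5R,8S,9S,10R)-8-Hydroxy-N-[(1S)-1-phenylethyl]-14,15,16-trinorlabdan-13-amide F6 is separated by chromatography or crystallisation from (5S,8R,9R,10S)-8-hydroxy-N-[(1S)-1-phenylethyl]-14,15,16-trinorlabdan-13-amide F7. Warming F6 in aqueous H2SO4/dioxane closes the lactone again to 6 and releases the amine.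

**Step 5 (position of the new double bond).** The exo/endo ratio may be poor. The fallback sets out from 7 and comes back at 9. Compound 7 is dehydrated without regard to position (POCl3, pyridine, 0 °C). The endocyclic part, mainly (5R,9R,10R)-N-methoxy-N-methyl-14,15,16-trinorlabd-7-en-13-amide F8, is then moved to the exocyclic position by photochemical contra-thermodynamic positional isomerisation. This uses Na4W10O32 as hydrogen-atom abstractor and Co(dmgH)2(py)Cl as relay under 390 nm light in MeCN, and gives 9. It is the least certain of the three fallbacks, because abstraction at C6 could compete with abstraction at C17.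

## Further compounds

F1 | step 8 | (5R,9R,10R)-14,15,16-trinorlabd-8(17)-en-13-al | C=C1CC[C@@H]2C(C)(C)CCC[C@@]2(C)[C@@H]1CCC=O
F2 | step 8 | (5R,9R,10R)-16-hydroxy-14,15-dinorlabd-8(17)-en-13-one | C=C1CC[C@@H]2C(C)(C)CCC[C@@]2(C)[C@@H]1CCC(=O)CO
F3 | step 8 | (5R,9R,10R)-13-oxo-14,15-dinorlabd-8(17)-en-16-yl 2-methylpropanoate | C=C1CC[C@@H]2C(C)(C)CCC[C@@]2(C)[C@@H]1CCC(=O)COC(=O)C(C)C
F4 | step 8 | 2-(trimethylsilyl)ethyl (5R,9R,10R,13E)-16-(2-methylpropanoyloxy)labda-8(17),13-dien-15-oate | C=C1CC[C@@H]2C(C)(C)CCC[C@@]2(C)[C@@H]1CC/C(=C\C(=O)OCC[Si](C)(C)C)COC(=O)C(C)C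
F5 | step 3 | rac-ambreinolide (1:1 mixture of 6 and its mirror image) | C[C@]12CC[C@@H]3C(C)(C)CCC[C@@]3(C)[C@@H]1CCC(=O)O2.C[C@@]12CC[C@H]3C(C)(C)CCC[C@]3(C)[C@H]1CCC(=O)O2
F6 | step 3 | (5R,8S,9S,10R)-8-hydroxy-N-[(1S)-1-phenylethyl]-14,15,16-trinorlabdan-13-amide | C[C@]1(O)CC[C@@H]2C(C)(C)CCC[C@@]2(C)[C@@H]1CCC(=O)N[C@@H](C)c1ccccc1
F7 | step 3 | (5S,8R,9R,10S)-8-hydroxy-N-[(1S)-1-phenylethyl]-14,15,16-trinorlabdan-13-amide | C[C@@]1(O)CC[C@H]2C(C)(C)CCC[C@]2(C)[C@H]1CCC(=O)N[C@@H](C)c1ccccc1
F8 | step 5 | (5R,9R,10R)-N-methoxy-N-methyl-14,15,16-trinorlabd-7-en-13-amide | CC1=CC[C@@H]2C(C)(C)CCC[C@@]2(C)[C@@H]1CCC(=O)N(C)OC
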